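**Retrosynthetic overview**

1. Feature: on the benzo ring C4a–C5–C6–C7–C8–C8a of the 2,5-dihydroxy-1,4-naphthoquinone, C6 carries the di-ortho-substituted 2,4-dihydroxy-6-methylbenzoyl group and C7 the CH2 link to C6 of the 4-hydroxy-2-pyranone, both beside the C5 oxygen. A 3-alkoxyaryne that inserts into the C(=O)–CH2 bond of a β-keto ester gives exactly this vicinal acyl/CH2C(=O) pair.
2. Disconnections: pyranone ring to arylacetic acid plus dioxinone (acylketene lactonisation); C6–C(=O) and C7–CH2 to a 5-methoxy-6,7-naphthalyne plus benzyl-protected orsellinoylacetate; hydroxyquinone to the 1,2,4-trimethoxy ring (oxidative demethylation, hydrolysis).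
3. Aryne precursor: 1,2,4-trimethoxynaphthalene-5,7-diol from Claisen cyclisation of an ortho-acetonyl benzoate made from 2,4,5-trimethoxybenzoic acid; then C7 carbamate, C5 methyl ether, carbamate-directed C6 silylation, triflate.
4. Ring order: benzo ring C4a–C8a (step 4), no ring in the key step, pyranone (step 15), quinone unmasked (step 16).

Key step: step 12

Remark: locants C1–C8 in the text are those of the target naphthoquinone (C1=O, C2–OH, C4=O, C5–OH, C6 aroyl, C7 CH2); lithiated species and enolates are treated as conjugate bases of numbered compounds and carry no number of their own. The target has no stereocentre.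

**Route**

Step 1
Reactants: 1 2,4,5-trimethoxybenzoic acid
Product: 2 2,4,5-trimethoxy-6-methylbenzoic acid
Conditions: s-BuLi (2.2 equiv), TMEDA, THF, −78 °C; MeI, −78 °C to rt; aq. HCl
Reagents that add atoms: iodomethane, CI
Why: Carboxylate-directed ortho-lithiation (directed ortho metalation of an unprotected benzoic acid): after O–H deprotonation the second equivalent of base removes H6, the only proton ortho to the carboxylate and further acidified by the neighbouring methoxy group, and the aryllithium is methylated by MeI.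

Step 2
Reactants: 2 2,4,5-trimethoxy-6-methylbenzoic acid
Product: 3 methyl 2,4,5-trimethoxy-6-methylbenzoate
Conditions: MeI, K2CO3, DMF, rt
Reagents that add atoms: iodomethane, CI
Why: SN2 O-alkylation of the carboxylate esterifies the hindered acid at oxygen and not at the shielded carbonyl, and gives the methyl ester needed for the Claisen ring closure.

Step 3
Reactants: 3 methyl 2,4,5-trimethoxy-6-methylbenzoate
Product: 4 methyl 2,4,5-trimethoxy-6-(2-oxopropyl)benzoate
Conditions: LDA (1.2 equiv), THF, −78 °C; N-methoxy-N-methylacetamide, −78 to −20 °C; AcOH quench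
Reagents that add atoms: N-methoxy-N-methylacetamide, CC(=O)N(C)OC
Why: Lateral (benzylic) lithiation of an ortho-toluate followed by acylation with an N-methoxy-N-methylamide; the di-ortho-substituted ester resists self-condensation and the chelated tetrahedral adduct releases the ketone only on quench.

Step 4
Reactants: 4 methyl 2,4,5-trimethoxy-6-(2-oxopropyl)benzoate
Product: 5 5,6,8-trimethoxynaphthalene-1,3-diol (1,2,4-trimethoxynaphthalene-5,7-diol in target numbering)
Conditions: NaOMe (3 equiv), MeOH, 65 °C, Ar; cold 1 M HCl; used at once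
Reagents that add atoms: none
Why: Intramolecular Claisen (Dieckmann-type) condensation: the methyl-ketone enolate attacks the ester carbonyl (6-exo-trig) and the cyclic 1,3-dione tautomerises irreversibly to the aromatic naphthalene-1,3-diol, which closes the benzo ring C4a–C5–C6–C7–C8–C8a.

Step 5
Reactants: 5 5,6,8-trimethoxynaphthalene-1,3-diol
Product: 6 4-hydroxy-5,7,8-trimethoxynaphthalen-2-yl propan-2-ylcarbamate (C7 carbamate, C5 hydroxyl)
Conditions: i-PrNCO (1.05 equiv), Et3N (0.2 equiv), CH2Cl2, 0 °C to rt, Ar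
Reagents that add atoms: isopropyl isocyanate, CC(C)N=C=O
Why: Amine-catalysed addition of a phenol to an isocyanate (carbamoylation); with one equivalent the unhindered, more acidic C7 hydroxyl should react in preference to the C5 hydroxyl, which is peri to the C4 methoxy group, hydrogen-bonded to it and shielded.

Step 6
Reactants: 6 4-hydroxy-5,7,8-trimethoxynaphthalen-2-yl propan-2-ylcarbamate
Product: 7 4,5,7,8-tetramethoxynaphthalen-2-yl propan-2-ylcarbamate
Conditions: PPh3, DIAD, THF, 0 °C (betaine preformed); MeOH, then 6, 0 °C to rt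
Reagents that add atoms: methanol, CO
Why: Mitsunobu etherification with methanol methylates the remaining naphthol under neutral conditions, which avoids the base-induced E1cB loss of the N–H carbamate that carbonate/MeI could cause.

Step 7
Reactants: 7 4,5,7,8-tetramethoxynaphthalen-2-yl propan-2-ylcarbamate
Product: 10 4,5,7,8-tetramethoxy-3-(trimethylsilyl)naphthalen-2-yl propan-2-ylcarbamate, via N-TBS carbamate 8 (not isolated), via N-TBS C-TMS carbamate 9 (not isolated)
Conditions: TBSOTf (1.1 equiv), TMEDA, Et2O, 0 °C to rt; n-BuLi (2 equiv), TMEDA, −78 °C; TMSCl, −78 °C to rt; cold aq. NaHSO4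
Reagents that add atoms: chlorotrimethylsilane, C[Si](C)(C)Cl
Why: Directed ortho metalation of an O-aryl carbamate: after N-silylation in the flask the carbamate directs lithiation to C6, the site flanked by the carbamate and the C5 methoxy oxygen, TMSCl traps the aryllithium and the N–Si bond is hydrolysed in the acidic work-up.

Step 8
Reactants: 10 4,5,7,8-tetramethoxy-3-(trimethylsilyl)naphthalen-2-yl propan-2-ylcarbamate
Product: 12 4,5,7,8-tetramethoxy-3-(trimethylsilyl)naphthalen-2-yl trifluoromethanesulfonate, via silyl naphthol 11 (not isolated)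
Conditions: Et2NH, DBU, MeCN, 40 °C; then PhNTf2, rt
Reagents that add atoms: N-phenylbis(trifluoromethanesulfonimide), O=S(=O)(N(c1ccccc1)S(=O)(=O)C(F)(F)F)C(F)(F)F
Why: E1cB cleavage of the N-monoalkyl carbamate (the isocyanate is scavenged by Et2NH) releases the naphthoxide, which is O-triflated in the same flask to the ortho-silyl aryl triflate.

Step 9
Reactants: 13 ethyl 2,4-dihydroxy-6-methylbenzoate
Product: 14 ethyl 2,4-bis(benzyloxy)-6-methylbenzoate
Conditions: BnBr (2.5 equiv), K2CO3, DMF, 60 °C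
Reagents that add atoms: benzyl bromide, BrCc1ccccc1
Why: Williamson etherification of both phenols; heating and excess benzyl bromide are needed for the hydroxyl that is hydrogen-bonded to the ester.

Step 10
Reactants: 14 ethyl 2,4-bis(benzyloxy)-6-methylbenzoate
Product: 15 2,4-bis(benzyloxy)-6-methylbenzoic acid
Conditions: KOH, DMSO/H2O, 90 °C; aq. HCl
Reagents that add atoms: potassium hydroxide, [K+].[OH-]
Why: Saponification of a di-ortho-substituted benzoate under forcing conditions; benzyl ethers are inert to base.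

Step 11
Reactants: 15 2,4-bis(benzyloxy)-6-methylbenzoic acid
Product: 17 methyl 3-[2,4-bis(benzyloxy)-6-methylphenyl]-3-oxopropanoate, via acid chloride 16 (not isolated)
Conditions: (COCl)2, cat. DMF, CH2Cl2, 0 °C to rt; concentrate; MeOAc/LDA (2.5 equiv of enolate), THF, −78 °C; 1 M HCl
Reagents that add atoms: methyl acetate, COC(C)=O
Why: Acid chloride formation followed by crossed Claisen-type C-acylation of the lithium enolate of methyl acetate; the second equivalent of enolate deprotonates the β-keto ester and so prevents a second addition.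

Step 12
Reactants: 12 4,5,7,8-tetramethoxy-3-(trimethylsilyl)naphthalen-2-yl trifluoromethanesulfonate; 17 methyl 3-[2,4-bis(benzyloxy)-6-methylphenyl]-3-oxopropanoate
Product: 19 methyl 2-[3-(2,4-bis(benzyloxy)-6-methylbenzoyl)-4,5,7,8-tetramethoxynaphthalen-2-yl]acetate, via 6,7-naphthalyne 18 (not isolated)
Conditions: CsF (3 equiv), MeCN, 80 °C; 12 in slight excess (1.3 equiv)
Reagents that add atoms: none
Why: Fluoride attacks silicon of 12 and triflate leaves to give naphthalyne 18; the caesium enolate of 17 adds through its α-carbon to C7, the C6 aryl anion attacks the adjacent ketone carbonyl (4-exo-trig), and the benzocyclobutenoxide so formed opens by retro-aldol cleavage of the Cα–C(O) bond to the ester enolate, which is protonated. The closest known reaction type is the acyl-alkylation of arynes by β-keto esters (formal insertion into the C(=O)–Cα σ-bond), established for aroylacetates and for 3-alkoxyarynes. No ring remains in the product, since the four-membered ring is only a transient intermediate, and no stereocentre is formed. The step needs regioselective addition to the unsymmetrical aryne: the C5 methoxy group polarises and distorts the triple bond so that the nucleophile attacks the remote carbon C7 and the charge develops at C6 next to the σ-withdrawing oxygen, which places the aroyl group on C6 and the acetate arm on C7. It also needs ring closure to outrun protonation of the aryl anion, which the aprotic medium and the slow release of aryne from the sparingly soluble fluoride favour, and acyl rather than methoxycarbonyl migration, which follows from the higher electrophilicity of the ketone; the hindered ketone is thus built by intramolecular acyl transfer and not by attack on a shielded carbonyl from outside.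

Step 13
Reactants: 19 methyl 2-[3-(2,4-bis(benzyloxy)-6-methylbenzoyl)-4,5,7,8-tetramethoxynaphthalen-2-yl]acetate
Product: 20 2-[3-(2,4-bis(benzyloxy)-6-methylbenzoyl)-4,5,7,8-tetramethoxynaphthalen-2-yl]acetic acid
Conditions: LiOH, THF/H2O, rt; 1 M HCl
Reagents that add atoms: lithium hydroxide, [Li+].[OH-]
Why: Saponification of the unhindered methyl arylacetate; the tetra-ortho-substituted diaryl ketone is inert to hydroxide.

Step 14
Reactants: 20 2-[3-(2,4-bis(benzyloxy)-6-methylbenzoyl)-4,5,7,8-tetramethoxynaphthalen-2-yl]acetic acid; 21 2,2,6-trimethyl-4H-1,3-dioxin-4-one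
Product: 23 6-{3-[3-(2,4-bis(benzyloxy)-6-methylbenzoyl)-4,5,7,8-tetramethoxynaphthalen-2-yl]-2-oxopropyl}-2,2-dimethyl-4H-1,3-dioxin-4-one, via acyl imidazole 22 (not isolated)
Conditions: 20, CDI, THF, rt; added to 21/LiHMDS (3 equiv), THF, −78 to −40 °C; 1 M HCl
Reagents that add atoms: none
Why: Activation of the acid as the acyl imidazole and γ-C-acylation of the lithium dienolate of the dioxinone (vinylogous Claisen condensation); the excess of dienolate absorbs the proton of the more acidic diketo product.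

Step 15
Reactants: 23 6-{3-[3-(2,4-bis(benzyloxy)-6-methylbenzoyl)-4,5,7,8-tetramethoxynaphthalen-2-yl]-2-oxopropyl}-2,2-dimethyl-4H-1,3-dioxin-4-one
Product: 25 6-{[3-(2,4-bis(benzyloxy)-6-methylbenzoyl)-4,5,7,8-tetramethoxynaphthalen-2-yl]methyl}-4-hydroxy-2H-pyran-2-one, via acylketene 24 (not isolated)
Conditions: toluene, 110 °C
Reagents that add atoms: none
Why: Thermal retro-hetero-Diels–Alder loss of acetone gives the acylketene, which is captured by the enol oxygen of the δ-ketone (six-membered lactonisation) and tautomerises to the 4-hydroxy-2-pyranone.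

Step 16
Reactants: 25 6-{[3-(2,4-bis(benzyloxy)-6-methylbenzoyl)-4,5,7,8-tetramethoxynaphthalen-2-yl]methyl}-4-hydroxy-2H-pyran-2-one
Product: 26 6-{[3-(2,4-bis(benzyloxy)-6-methylbenzoyl)-4,7-dimethoxy-5,8-dioxo-5,8-dihydronaphthalen-2-yl]methyl}-4-hydroxy-2H-pyran-2-one (2,5-dimethoxy-1,4-naphthoquinone in target numbering)
Conditions: CAN (2.5 equiv), MeCN/H2O, 0 °C
Reagents that add atoms: water, O
Why: Oxidative demethylation by cerium(IV) (arene radical cation, attack of water): the para-related C1/C4 methoxy groups of the most electron-rich ring become the 1,4-quinone, while the C2 and C5 methoxy groups, the benzyl ethers and the acyl-deactivated resorcinol ring should remain.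

Step 17
Reactants: 26 6-{[3-(2,4-bis(benzyloxy)-6-methylbenzoyl)-4,7-dimethoxy-5,8-dioxo-5,8-dihydronaphthalen-2-yl]methyl}-4-hydroxy-2H-pyran-2-one
Product: 27 6-{[3-(2,4-bis(benzyloxy)-6-methylbenzoyl)-7-hydroxy-4-methoxy-5,8-dioxo-5,8-dihydronaphthalen-2-yl]methyl}-4-hydroxy-2H-pyran-2-one (2-hydroxy-5-methoxy-1,4-naphthoquinone in target numbering)
Conditions: 1 M NaOH, THF/H2O, 0 °C to rt, Ar; 1 M HCl
Reagents that add atoms: sodium hydroxide, [Na+].[OH-]
Why: Addition–elimination at C2 of the methoxyquinone (hydrolysis of a vinylogous ester) by hydroxide; the pyranone is held as its enolate during the short exposure to base.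

Step 18
Reactants: 27 6-{[3-(2,4-bis(benzyloxy)-6-methylbenzoyl)-7-hydroxy-4-methoxy-5,8-dioxo-5,8-dihydronaphthalen-2-yl]methyl}-4-hydroxy-2H-pyran-2-one
Product: 28 6-(2,4-dihydroxy-6-methylbenzoyl)-2,5-dihydroxy-7-[(4-hydroxy-2-oxo-2H-pyran-6-yl)methyl]naphthalene-1,4-dione (target)
Conditions: BCl3 (excess), pentamethylbenzene, CH2Cl2, −78 to 0 °C; MeOH/H2O quench
Reagents that add atoms: none
Why: Lewis acid ether cleavage with BCl3: the C5 methyl ether is removed by chelation to the peri C4 carbonyl and the C6 ketone, and the two benzyl ethers are cleaved with pentamethylbenzene as benzyl cation scavenger, which avoids hydrogenation of the quinone or pyranone.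

**Compound list**

1 | 2,4,5-trimethoxybenzoic acid | COc1cc(OC)c(C(=O)O)cc1OC | starting material
2 | 2,4,5-trimethoxy-6-methylbenzoic acid | COc1cc(OC)c(C(=O)O)c(C)c1OC | intermediate
3 | methyl 2,4,5-trimethoxy-6-methylbenzoate | COC(=O)c1c(C)c(OC)c(OC)cc1OC | intermediate
4 | methyl 2,4,5-trimethoxy-6-(2-oxopropyl)benzoate | COC(=O)c1c(CC(C)=O)c(OC)c(OC)cc1OC | intermediate
5 | 5,6,8-trimethoxynaphthalene-1,3-diol | Oc1cc(O)c2c(OC)cc(OC)c(OC)c2c1 | intermediate
6 | 4-hydroxy-5,7,8-trimethoxynaphthalen-2-yl propan-2-ylcarbamate | CC(C)NC(=O)Oc1cc(O)c2c(OC)cc(OC)c(OC)c2c1 | intermediate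
7 | 4,5,7,8-tetramethoxynaphthalen-2-yl propan-2-ylcarbamate | CC(C)NC(=O)Oc1cc(OC)c2c(OC)cc(OC)c(OC)c2c1 | intermediate
8 | 4,5,7,8-tetramethoxynaphthalen-2-yl N-(tert-butyldimethylsilyl)-N-(propan-2-yl)carbamate | CC(C)N(C(=O)Oc1cc(OC)c2c(OC)cc(OC)c(OC)c2c1)[Si](C)(C)C(C)(C)C | intermediate
9 | 4,5,7,8-tetramethoxy-3-(trimethylsilyl)naphthalen-2-yl N-(tert-butyldimethylsilyl)-N-(propan-2-yl)carbamate | CC(C)N(C(=O)Oc1cc2c(OC)c(OC)cc(OC)c2c(OC)c1[Si](C)(C)C)[Si](C)(C)C(C)(C)C | intermediate
10 | 4,5,7,8-tetramethoxy-3-(trimethylsilyl)naphthalen-2-yl propan-2-ylcarbamate | CC(C)NC(=O)Oc1cc2c(OC)c(OC)cc(OC)c2c(OC)c1[Si](C)(C)C | intermediate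
11 | 4,5,7,8-tetramethoxy-3-(trimethylsilyl)naphthalen-2-ol | Oc1cc2c(OC)c(OC)cc(OC)c2c(OC)c1[Si](C)(C)C | intermediate
12 | 4,5,7,8-tetramethoxy-3-(trimethylsilyl)naphthalen-2-yl trifluoromethanesulfonate | COc1cc(OC)c2c(OC)c([Si](C)(C)C)c(OS(=O)(=O)C(F)(F)F)cc2c1OC | intermediate
13 | ethyl 2,4-dihydroxy-6-methylbenzoate | CCOC(=O)c1c(C)cc(O)cc1O | starting material
14 | ethyl 2,4-bis(benzyloxy)-6-methylbenzoate | CCOC(=O)c1c(C)cc(OCc2ccccc2)cc1OCc1ccccc1 | intermediate
15 | 2,4-bis(benzyloxy)-6-methylbenzoic acid | Cc1cc(OCc2ccccc2)cc(OCc2ccccc2)c1C(=O)O | intermediate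
16 | 2,4-bis(benzyloxy)-6-methylbenzoyl chloride | Cc1cc(OCc2ccccc2)cc(OCc2ccccc2)c1C(=O)Cl | intermediate
17 | methyl 3-[2,4-bis(benzyloxy)-6-methylphenyl]-3-oxopropanoate | COC(=O)CC(=O)c1c(C)cc(OCc2ccccc2)cc1OCc1ccccc1 | intermediate
18 | 1,5,6,8-tetramethoxy-2,3-didehydronaphthalene (6,7-naphthalyne in target numbering) | COC1=C(OC)C=C(OC)C2=C(OC)C#CC=C12 | intermediate
19 | methyl 2-[3-(2,4-bis(benzyloxy)-6-methylbenzoyl)-4,5,7,8-tetramethoxynaphthalen-2-yl]acetate | COC(=O)Cc1cc2c(OC)c(OC)cc(OC)c2c(OC)c1C(=O)c1c(C)cc(OCc2ccccc2)cc1OCc1ccccc1 | intermediate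
20 | 2-[3-(2,4-bis(benzyloxy)-6-methylbenzoyl)-4,5,7,8-tetramethoxynaphthalen-2-yl]acetic acid | OC(=O)Cc1cc2c(OC)c(OC)cc(OC)c2c(OC)c1C(=O)c1c(C)cc(OCc2ccccc2)cc1OCc1ccccc1 | intermediate
21 | 2,2,6-trimethyl-4H-1,3-dioxin-4-one | CC1=CC(=O)OC(C)(C)O1 | starting material
22 | 1-{[3-(2,4-bis(benzyloxy)-6-methylbenzoyl)-4,5,7,8-tetramethoxynaphthalen-2-yl]acetyl}-1H-imidazole | O=C(Cc1cc2c(OC)c(OC)cc(OC)c2c(OC)c1C(=O)c1c(C)cc(OCc2ccccc2)cc1OCc1ccccc1)n1ccnc1 | intermediate
23 | 6-{3-[3-(2,4-bis(benzyloxy)-6-methylbenzoyl)-4,5,7,8-tetramethoxynaphthalen-2-yl]-2-oxopropyl}-2,2-dimethyl-4H-1,3-dioxin-4-one | CC1(C)OC(=O)C=C(CC(=O)Cc2cc3c(OC)c(OC)cc(OC)c3c(OC)c2C(=O)c2c(C)cc(OCc3ccccc3)cc2OCc2ccccc2)O1 | intermediate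
24 | 6-[3-(2,4-bis(benzyloxy)-6-methylbenzoyl)-4,5,7,8-tetramethoxynaphthalen-2-yl]-3,5-dioxohex-1-en-1-one (acylketene) | O=C=CC(=O)CC(=O)Cc1cc2c(OC)c(OC)cc(OC)c2c(OC)c1C(=O)c1c(C)cc(OCc2ccccc2)cc1OCc1ccccc1 | intermediate
25 | 6-{[3-(2,4-bis(benzyloxy)-6-methylbenzoyl)-4,5,7,8-tetramethoxynaphthalen-2-yl]methyl}-4-hydroxy-2H-pyran-2-one | O=c1cc(O)cc(Cc2cc3c(OC)c(OC)cc(OC)c3c(OC)c2C(=O)c2c(C)cc(OCc3ccccc3)cc2OCc2ccccc2)o1 | intermediate
26 | 6-{[3-(2,4-bis(benzyloxy)-6-methylbenzoyl)-4,7-dimethoxy-5,8-dioxo-5,8-dihydronaphthalen-2-yl]methyl}-4-hydroxy-2H-pyran-2-one | COC1=CC(=O)c2c(OC)c(C(=O)c3c(C)cc(OCc4ccccc4)cc3OCc3ccccc3)c(Cc3cc(O)cc(=O)o3)cc2C1=O | intermediate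
27 | 6-{[3-(2,4-bis(benzyloxy)-6-methylbenzoyl)-7-hydroxy-4-methoxy-5,8-dioxo-5,8-dihydronaphthalen-2-yl]methyl}-4-hydroxy-2H-pyran-2-one | OC1=CC(=O)c2c(OC)c(C(=O)c3c(C)cc(OCc4ccccc4)cc3OCc3ccccc3)c(Cc3cc(O)cc(=O)o3)cc2C1=O | intermediate
28 | 6-(2,4-dihydroxy-6-methylbenzoyl)-2,5-dihydroxy-7-[(4-hydroxy-2-oxo-2H-pyran-6-yl)methyl]naphthalene-1,4-dione | Cc1cc(O)cc(O)c1C(=O)c1c(Cc2cc(O)cc(=O)o2)cc2c(c1O)C(=O)C=C(O)C2=O | target

**Step count and risks**

Total steps: 18. Longest linear sequence: 15 (steps 1–8, then 12–18); the keto ester branch (steps 9–11) joins at step 12.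

Step 12 (most likely to fail). After C-arylation, the C6 aryl anion may be protonated by the acidic keto ester before it closes on the carbonyl shielded by two ortho groups, or it may close on the ester carbonyl so that the methoxycarbonyl group migrates instead of the aroyl group. The fallback forms the two bonds one after the other without an aryne. It sets out from carbamate 7 and acid chloride 16. Carbamate 7 is N-silylated to 8 and lithiated at C6 as in step 7, and the aryllithium is acylated at −78 °C with 16 (a second addition to the tetra-ortho-substituted ketone is not possible) to give 3-[2,4-bis(benzyloxy)-6-methylbenzoyl]-4,5,7,8-tetramethoxynaphthalen-2-yl N-(tert-butyldimethylsilyl)-N-(propan-2-yl)carbamate F1, which loses the N-silyl group in the acidic work-up to give 3-[2,4-bis(benzyloxy)-6-methylbenzoyl]-4,5,7,8-tetramethoxynaphthalen-2-yl propan-2-ylcarbamate F2. Et2NH/DBU in MeCN cleaves the carbamate to [2,4-bis(benzyloxy)-6-methylphenyl](3-hydroxy-1,5,6,8-tetramethoxynaphthalen-2-yl)methanone F3, and PhNTf2 with K2CO3 gives 3-[2,4-bis(benzyloxy)-6-methylbenzoyl]-4,5,7,8-tetramethoxynaphthalen-2-yl trifluoromethanesulfonate F4. Negishi coupling of F4 with the Reformatsky reagent BrZnCH2CO2Et (Pd2(dba)3, XPhos, THF, 65 °C) gives ethyl 2-[3-(2,4-bis(benzyloxy)-6-methylbenzoyl)-4,5,7,8-tetramethoxynaphthalen-2-yl]acetate F5, and LiOH in THF/H2O hydrolyses it to acid 20, where the route is rejoined (steps 8, 12 and 13 are not needed).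

Step 5. The two hydroxyl groups may be poorly discriminated (bis-carbamoylation or reaction at the C5 hydroxyl), and the electron-rich diol may be oxidised by air during handling. The fallback uses a different selectivity principle, acid-catalysed etherification through the keto tautomer, which touches only the C7 hydroxyl (vinylogous acid). It sets out from diol 5: allyl alcohol with dry HCl at rt should give 3-(allyloxy)-5,6,8-trimethoxynaphthalen-1-ol F6; MeI/K2CO3 in acetone then methylates the C5 hydroxyl to 7-(allyloxy)-1,2,4,5-tetramethoxynaphthalene F7; Pd(PPh3)4 with morpholine removes the allyl group to give 4,5,7,8-tetramethoxynaphthalen-2-ol F8; i-PrNCO with catalytic Et3N then gives carbamate 7, where the route is rejoined (steps 5 and 6 are replaced).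

Step 14. The dienolate may enolise the arylacetyl imidazole (ketene formation, self-condensation), acylate at oxygen, or be quenched by the more acidic product so that conversion stops. The fallback replaces the acylation by an aldol addition and an oxidation. It sets out from ester 19: DIBAL-H in CH2Cl2 at −78 °C gives 2-[3-(2,4-bis(benzyloxy)-6-methylbenzoyl)-4,5,7,8-tetramethoxynaphthalen-2-yl]acetaldehyde F9 (the shielded diaryl ketone should not be reduced). Dioxinone 21 is converted with LiHMDS/TMSCl into [(2,2-dimethyl-6-methylidene-6H-1,3-dioxin-4-yl)oxy]trimethylsilane F10, which adds to F9 in a vinylogous Mukaiyama aldol reaction (BF3·OEt2, CH2Cl2, −78 °C; no base, so the enolisable aldehyde is not deprotonated) to give racemic 6-{3-[3-(2,4-bis(benzyloxy)-6-methylbenzoyl)-4,5,7,8-tetramethoxynaphthalen-2-yl]-2-hydroxypropyl}-2,2-dimethyl-4H-1,3-dioxin-4-one F11. Dess–Martin oxidation removes the carbinol centre and gives diketo-dioxinone 23, where the route is rejoined (steps 13 and 14 are replaced).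

**Further compounds**

F1 | step 12 | 3-[2,4-bis(benzyloxy)-6-methylbenzoyl]-4,5,7,8-tetramethoxynaphthalen-2-yl N-(tert-butyldimethylsilyl)-N-(propan-2-yl)carbamate | CC(C)N(C(=O)Oc1cc2c(OC)c(OC)cc(OC)c2c(OC)c1C(=O)c1c(C)cc(OCc2ccccc2)cc1OCc1ccccc1)[Si](C)(C)C(C)(C)C
F2 | step 12 | 3-[2,4-bis(benzyloxy)-6-methylbenzoyl]-4,5,7,8-tetramethoxynaphthalen-2-yl propan-2-ylcarbamate | CC(C)NC(=O)Oc1cc2c(OC)c(OC)cc(OC)c2c(OC)c1C(=O)c1c(C)cc(OCc2ccccc2)cc1OCc1ccccc1
F3 | step 12 | [2,4-bis(benzyloxy)-6-methylphenyl](3-hydroxy-1,5,6,8-tetramethoxynaphthalen-2-yl)methanone | Oc1cc2c(OC)c(OC)cc(OC)c2c(OC)c1C(=O)c1c(C)cc(OCc2ccccc2)cc1OCc1ccccc1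
F4 | step 12 | 3-[2,4-bis(benzyloxy)-6-methylbenzoyl]-4,5,7,8-tetramethoxynaphthalen-2-yl trifluoromethanesulfonate | O=S(=O)(Oc1cc2c(OC)c(OC)cc(OC)c2c(OC)c1C(=O)c1c(C)cc(OCc2ccccc2)cc1OCc1ccccc1)C(F)(F)F
F5 | step 12 | ethyl 2-[3-(2,4-bis(benzyloxy)-6-methylbenzoyl)-4,5,7,8-tetramethoxynaphthalen-2-yl]acetate | CCOC(=O)Cc1cc2c(OC)c(OC)cc(OC)c2c(OC)c1C(=O)c1c(C)cc(OCc2ccccc2)cc1OCc1ccccc1
F6 | step 5 | 3-(allyloxy)-5,6,8-trimethoxynaphthalen-1-ol | C=CCOc1cc(O)c2c(OC)cc(OC)c(OC)c2c1
F7 | step 5 | 7-(allyloxy)-1,2,4,5-tetramethoxynaphthalene | C=CCOc1cc(OC)c2c(OC)cc(OC)c(OC)c2c1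
F8 | step 5 | 4,5,7,8-tetramethoxynaphthalen-2-ol | Oc1cc(OC)c2c(OC)cc(OC)c(OC)c2c1
F9 | step 14 | 2-[3-(2,4-bis(benzyloxy)-6-methylbenzoyl)-4,5,7,8-tetramethoxynaphthalen-2-yl]acetaldehyde | O=CCc1cc2c(OC)c(OC)cc(OC)c2c(OC)c1C(=O)c1c(C)cc(OCc2ccccc2)cc1OCc1ccccc1
F10 | step 14 | [(2,2-dimethyl-6-methylidene-6H-1,3-dioxin-4-yl)oxy]trimethylsilane | C=C1C=C(O[Si](C)(C)C)OC(C)(C)O1
F11 | step 14 | 6-{3-[3-(2,4-bis(benzyloxy)-6-methylbenzoyl)-4,5,7,8-tetramethoxynaphthalen-2-yl]-2-hydroxypropyl}-2,2-dimethyl-4H-1,3-dioxin-4-one (racemic) | CC1(C)OC(=O)C=C(CC(O)Cc2cc3c(OC)c(OC)cc(OC)c3c(OC)c2C(=O)c2c(C)cc(OCc3ccccc3)cc2OCc2ccccc2)O1
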